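**Retrosynthetic overview**

1. In both heterocycles N1 is bonded to C2(CH3), C2 sits next to the ester-bearing C3, and C6 carries the chain. Cutting N1a=C2a and, after taking ring B back to its imine, N1b=C2b opens both rings to one twofold-symmetric 26-membered diolide 17 with two acetyl and two azido groups.
2. 17 comes from the bis(isopropenyl) diolide 16 by double ozonolysis, so the epimerisable acyloxy ketone exists for one step only; 16 is the head-to-tail cyclodimer of hydroxy acid 13.
3. 13 is built from methyl 9-oxononanoate without protecting groups: C9–N by sulfinimine/butenyl Grignard addition and diazo transfer, C12–O by enone reduction.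
4. Ring order: macrocycle (step 10), then rings A and B together by double transannular Staudinger/aza-Wittig (step 12), then reduction of ring B only (step 13).

Key step: step 12

Remark: chain carbons are numbered C1 (carboxyl) to C14; C9, C12 and C13 become C6, C3 and C2 of each heterocycle (a = imine ring A, b = amine ring B). Compounds 2, 4 and 9 are taken as commercial.

**Step 1**
Reactants: 1 methyl 9-oxononanoate; 2 (R)-2-methylpropane-2-sulfinamide
Product: 3 methyl (9E)-9-{[(R)-tert-butylsulfinyl]imino}nonanoate
Conditions: CuSO4 (2 equiv), CH2Cl2, rt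
Reagents that add atoms: none
Why: Condensation of an aldehyde with the sulfinamide over a Lewis-acidic dehydrating agent should give the (E)-N-sulfinyl aldimine without touching the methyl ester, the sulfur stereocentre being carried in unchanged.

**Step 2**
Reactants: 3 methyl (9E)-9-{[(R)-tert-butylsulfinyl]imino}nonanoate; 4 but-3-enylmagnesium bromide
Product: 5 methyl (9R)-9-{[(R)-tert-butylsulfinyl]amino}tridec-12-enoate
Conditions: CH2Cl2, −78 to −48 °C; aq NH4Cl
Reagents that add atoms: none
Why: Grignard 1,2-addition to an N-tert-butanesulfinyl aldimine in a non-coordinating solvent runs through a six-membered chair transition state (Mg on the sulfinyl oxygen, tert-butyl equatorial) that should deliver butenyl to one face and set C9 as R, the imine reacting far faster than the ester in the cold and the minor diastereomer being removable by chromatography.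

**Step 3**
Reactants: 5 methyl (9R)-9-{[(R)-tert-butylsulfinyl]amino}tridec-12-enoate
Product: 6 methyl (9R)-9-aminotridec-12-enoate hydrochloride
Conditions: HCl (4 M in dioxane), MeOH, 0 °C to rt
Reagents that add atoms: hydrogen chloride, Cl
Why: Acidic methanolysis cleaves only the N–S bond of the sulfinamide, leaving the C9–N bond, the methyl ester and the alkene untouched.

**Step 4**
Reactants: 6 methyl (9R)-9-aminotridec-12-enoate hydrochloride
Product: 7 methyl (9R)-9-azidotridec-12-enoate
Conditions: imidazole-1-sulfonyl azide hydrogen sulfate, K2CO3, CuSO4·5H2O (cat.), MeOH, rt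
Reagents that add atoms: imidazole-1-sulfonyl azide hydrogen sulfate, [N-]=[N+]=NS(=O)(=O)n1ccnc1.OS(=O)(=O)O
Why: Copper-catalysed diazo transfer turns the primary amine into the azide with retention at C9 because the C–N bond is never broken.

**Step 5**
Reactants: 7 methyl (9R)-9-azidotridec-12-enoate
Product: 8 methyl (9R)-9-azido-12-oxododecanoate
Conditions: O3, pyridine, CH2Cl2, −78 °C
Reagents that add atoms: ozone, [O-][O+]=O
Why: Ozonolysis cleaves the terminal alkene to the C12 aldehyde, azide and ester being inert to ozone and the pyridine-promoted breakdown of the carbonyl oxide making a phosphine or sulfide reductant unnecessary.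

**Step 6**
Reactants: 8 methyl (9R)-9-azido-12-oxododecanoate; 9 isopropenylmagnesium bromide
Product: 10 methyl (9R,12RS)-9-azido-12-hydroxy-13-methyltetradec-13-enoate
Conditions: THF, −78 °C; aq NH4Cl
Reagents that add atoms: none
Why: Grignard 1,2-addition to the aldehyde outruns attack on the ester or azide at −78 °C, and the C12 epimer mixture is accepted because that centre is erased in step 7.

**Step 7**
Reactants: 10 methyl (9R,12RS)-9-azido-12-hydroxy-13-methyltetradec-13-enoate
Product: 11 methyl (9R)-9-azido-13-methyl-12-oxotetradec-13-enoate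
Conditions: Dess–Martin periodinane, CH2Cl2, 0 °C to rt
Reagents that add atoms: none
Why: Dess–Martin oxidation converts both allylic alcohol epimers into one isopropenyl ketone under near-neutral conditions; the enone is used at once and kept cold to avoid azide–enone cycloaddition.

**Step 8**
Reactants: 11 methyl (9R)-9-azido-13-methyl-12-oxotetradec-13-enoate
Product: 12 methyl (9R,12S)-9-azido-12-hydroxy-13-methyltetradec-13-enoate
Conditions: (R)-1-methyl-3,3-diphenyltetrahydro-1H,3H-pyrrolo[1,2-c][1,3,2]oxazaborole (20 mol %), catecholborane, toluene, −78 °C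
Reagents that add atoms: none
Why: Corey–Bakshi–Shibata reduction with the branched isopropenyl group as the large substituent should set C12 as S with the (R)-catalyst, while catecholborane at −78 °C spares azide, ester and the 1,1-disubstituted alkene.

**Step 9**
Reactants: 12 methyl (9R,12S)-9-azido-12-hydroxy-13-methyltetradec-13-enoate
Product: 13 (9R,12S)-9-azido-12-hydroxy-13-methyltetradec-13-enoic acid
Conditions: LiOH, THF/MeOH/H2O, rt; then dilute HCl
Reagents that add atoms: lithium hydroxide, [Li+].[OH-]
Why: Saponification of the methyl ester meets no base-sensitive centre, since C12 bears an alkene and not yet a ketone.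

**Step 10**
Reactants: 13 (9R,12S)-9-azido-12-hydroxy-13-methyltetradec-13-enoic acid (two molecules)
Product: 16 (10R,13S,23R,26S)-10,23-diazido-13,26-di(prop-1-en-2-yl)-1,14-dioxacyclohexacosane-2,15-dione, via monomer mixed anhydride 14 (not isolated), via linear dimer mixed anhydride 15 (not isolated)
Conditions: 2,4,6-trichlorobenzoyl chloride, Et3N, THF, rt; then slow addition to DMAP, toluene, 40 °C (about 10 mM)
Reagents that add atoms: none
Why: Yamaguchi esterification at moderate dilution should favour head-to-tail dimerisation followed by 26-membered ring closure over the strained 13-membered monolide; no stereocentre is touched, and the temperature is held low to avoid azide–alkene cycloaddition.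

**Step 11**
Reactants: 16 (10R,13S,23R,26S)-10,23-diazido-13,26-di(prop-1-en-2-yl)-1,14-dioxacyclohexacosane-2,15-dione
Product: 17 (10R,13S,23R,26S)-13,26-diacetyl-10,23-diazido-1,14-dioxacyclohexacosane-2,15-dione
Conditions: O3, pyridine, CH2Cl2, −78 °C
Reagents that add atoms: ozone, [O-][O+]=O
Why: Twofold ozonolysis of the 1,1-disubstituted alkenes unveils both acetyl groups under cold, neutral conditions, so the new α-acyloxy ketone centres never meet base and the azides stay intact.

**Step 12**
Reactants: 17 (10R,13S,23R,26S)-13,26-diacetyl-10,23-diazido-1,14-dioxacyclohexacosane-2,15-dione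
Product: 20 bis-imine diolide (each half a (3S,6R)-2-methyl-3,4,5,6-tetrahydropyridine bridged O–C3 to C6), via bis(iminophosphorane) 18 (not isolated), via imine iminophosphorane 19 (not isolated)
Conditions: PMe3 (2.4 equiv), THF, 0 °C to rt (40 °C if needed)
Reagents that add atoms: none
Why: PMe3 adds to the terminal nitrogen of each azide, the phosphazide loses N2, and each iminophosphorane nitrogen attacks the acetyl carbonyl of its own half to give an oxazaphosphetidine that collapses to C=N and Me3P=O. The closest known reaction is the intramolecular Staudinger/aza-Wittig cyclisation of 5-azido ketones to 2-substituted 3,4,5,6-tetrahydropyridines. Rings A and B each close in 6-exo-trig mode by forming N1–C2 across the macrocycle, which turns the monocyclic diolide into the tricyclic skeleton. No stereocentre is created, and C3 and C6 of both rings are carried through because no bond at them is made or broken and no external base or acid is present. The step needs ketone over ester selectivity and own-half over cross-ring selectivity: esters are inert to iminophosphoranes at this temperature, the ester carbonyl would need a seven-membered and the far acetyl a 13-membered transition state, and only the near acetyl lies within six-ring reach. Fast intramolecular capture should keep the basic iminophosphorane from epimerising C3.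

**Step 13**
Reactants: 20 bis-imine diolide
Product: 21 target CNP0304114.1
Conditions: NaBH(OAc)3 (0.4 equiv), AcOH, CH2Cl2, −20 °C; recovered 20 recycled
Reagents that add atoms: none
Why: Acyloxyborohydride reduction of the protonated cyclic ketimine should deliver hydride axially and anti to the C3b acyloxy group, which allylic strain with the C2b methyl holds pseudo-axial, giving the all-cis (2S) piperidine; substoichiometric hydride should reduce mainly one imine, and the more basic amine product is separable from 20, which is returned to the step.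

**Compound list**

1 | methyl 9-oxononanoate | O=CCCCCCCCC(=O)OC | starting material
2 | (R)-2-methylpropane-2-sulfinamide | CC(C)(C)[S@@](=O)N | starting material
3 | methyl (9E)-9-{[(R)-tert-butylsulfinyl]imino}nonanoate | CC(C)(C)[S@@](=O)/N=C/CCCCCCCC(=O)OC | intermediate
4 | but-3-enylmagnesium bromide | C=CCC[Mg]Br | starting material
5 | methyl (9R)-9-{[(R)-tert-butylsulfinyl]amino}tridec-12-enoate | CC(C)(C)[S@@](=O)N[C@@H](CCC=C)CCCCCCCC(=O)OC | intermediate
6 | methyl (9R)-9-aminotridec-12-enoate hydrochloride | C=CCC[C@H](N)CCCCCCCC(=O)OC.Cl | intermediate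
7 | methyl (9R)-9-azidotridec-12-enoate | C=CCC[C@H](N=[N+]=[N-])CCCCCCCC(=O)OC | intermediate
8 | methyl (9R)-9-azido-12-oxododecanoate | O=CCC[C@H](N=[N+]=[N-])CCCCCCCC(=O)OC | intermediate
9 | isopropenylmagnesium bromide | CC(=C)[Mg]Br | starting material
10 | methyl (9R,12RS)-9-azido-12-hydroxy-13-methyltetradec-13-enoate (C12 epimer mixture) | C=C(C)C(O)CC[C@H](N=[N+]=[N-])CCCCCCCC(=O)OC | intermediate
11 | methyl (9R)-9-azido-13-methyl-12-oxotetradec-13-enoate | C=C(C)C(=O)CC[C@H](N=[N+]=[N-])CCCCCCCC(=O)OC | intermediate
12 | methyl (9R,12S)-9-azido-12-hydroxy-13-methyltetradec-13-enoate | C=C(C)[C@@H](O)CC[C@H](N=[N+]=[N-])CCCCCCCC(=O)OC | intermediate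
13 | (9R,12S)-9-azido-12-hydroxy-13-methyltetradec-13-enoic acid | C=C(C)[C@@H](O)CC[C@H](N=[N+]=[N-])CCCCCCCC(=O)O | intermediate
14 | mixed anhydride of 13 and 2,4,6-trichlorobenzoic acid | C=C(C)[C@@H](O)CC[C@H](N=[N+]=[N-])CCCCCCCC(=O)OC(=O)c1c(Cl)cc(Cl)cc1Cl | intermediate
15 | linear head-to-tail dimer of 13 as its 2,4,6-trichlorobenzoic mixed anhydride | C=C(C)[C@@H](O)CC[C@H](N=[N+]=[N-])CCCCCCCC(=O)O[C@H](C(C)=C)CC[C@H](N=[N+]=[N-])CCCCCCCC(=O)OC(=O)c1c(Cl)cc(Cl)cc1Cl | intermediate
16 | (10R,13S,23R,26S)-10,23-diazido-13,26-di(prop-1-en-2-yl)-1,14-dioxacyclohexacosane-2,15-dione | O1[C@H](C(C)=C)CC[C@H](N=[N+]=[N-])CCCCCCCC(=O)O[C@H](C(C)=C)CC[C@H](N=[N+]=[N-])CCCCCCCC1=O | intermediate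
17 | (10R,13S,23R,26S)-13,26-diacetyl-10,23-diazido-1,14-dioxacyclohexacosane-2,15-dione | O1[C@H](C(C)=O)CC[C@H](N=[N+]=[N-])CCCCCCCC(=O)O[C@H](C(C)=O)CC[C@H](N=[N+]=[N-])CCCCCCCC1=O | intermediate
18 | (10R,13S,23R,26S)-13,26-diacetyl-10,23-bis[(trimethylphosphoranylidene)amino]-1,14-dioxacyclohexacosane-2,15-dione | O1[C@H](C(C)=O)CC[C@H](N=P(C)(C)C)CCCCCCCC(=O)O[C@H](C(C)=O)CC[C@H](N=P(C)(C)C)CCCCCCCC1=O | intermediate
19 | half-closed diolide: ring A formed as (3S,6R)-2-methyl-3,4,5,6-tetrahydropyridine, other half still acetyl plus trimethylphosphoranylideneamino | CC1=N[C@@H]2CCCCCCCC(=O)O[C@H](C(C)=O)CC[C@H](N=P(C)(C)C)CCCCCCCC(=O)O[C@H]1CC2 | intermediate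
20 | bis-imine diolide: 26-membered diolide whose two halves each carry a (3S,6R)-2-methyl-3,4,5,6-tetrahydropyridine ring (ester oxygen on C3, chain on C6) | CC1=N[C@@H]2CCCCCCCC(=O)O[C@H]3CC[C@@H](CCCCCCCC(=O)O[C@H]1CC2)N=C3C | intermediate
21 | CNP0304114.1: ring A (3S,6R)-2-methyl-3,4,5,6-tetrahydropyridine, ring B all-cis (2S,3S,6R)-2-methylpiperidine, joined by the two ester chains | CC1=N[C@@H]2CCCCCCCC(=O)O[C@H]3CC[C@@H](CCCCCCCC(=O)O[C@H]1CC2)N[C@H]3C | target

**Step count and risks**

Total step count: 13. Longest linear sequence: 13 steps (from 1).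

Steps most likely to fail:

Step 13. The reduction may run on statistically to the bis-amine, and hydride delivery at C2b may not be fully face-selective. Fallback: the two halves are made different before the macrocycle exists, so no selective reduction is needed.
- Setting out from 13, ozonolysis (O3, pyridine, CH2Cl2, −78 °C) should give (9R,12S)-9-azido-12-hydroxy-13-oxotetradecanoic acid F1.
- Hydrogenation (H2, Pd/C, MeOH) reduces the azide, the amine condenses with the ketone, and the cyclic imine is hydrogenated from the face opposite both ring substituents to the all-cis amino acid 8-[(2R,5S,6S)-5-hydroxy-6-methylpiperidin-2-yl]octanoic acid F2.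
- Boc2O and Na2CO3 in dioxane/water give 8-[(2R,5S,6S)-1-(tert-butoxycarbonyl)-5-hydroxy-6-methylpiperidin-2-yl]octanoic acid F3.
- Carbodiimide esterification (EDC·HCl, DMAP, CH2Cl2) with an excess of the unhindered allylic alcohol 12 gives the linear hetero-ester methyl ester F4.
- Me3SnOH in 1,2-dichloroethane at 60 °C cleaves only the methyl ester to the seco acid F5.
- Yamaguchi macrolactonisation at high dilution closes the unsymmetrical 26-membered diolide F6, which carries one N-Boc piperidine half and one azido isopropenyl half.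
- Ozonolysis unveils the single acetyl group in the azido ketone diolide F7.
- PMe3 in THF closes ring A alone to the N-Boc imine diolide F8.
- TFA in CH2Cl2 at 0 °C followed by neutralisation removes the Boc group, and the sequence comes back to the route at 21.

Step 10. Closure to the 13-membered monolide and chain growth to open oligomers may compete with head-to-tail cyclodimerisation. Fallback: stepwise assembly.
- Setting out from 12, TBSCl and imidazole in DMF give methyl (9R,12S)-9-azido-12-[(tert-butyldimethylsilyl)oxy]-13-methyltetradec-13-enoate F9.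
- LiOH gives (9R,12S)-9-azido-12-[(tert-butyldimethylsilyl)oxy]-13-methyltetradec-13-enoic acid F10.
- EDC·HCl/DMAP esterification with a second portion of 12 gives the silylated linear dimer methyl ester F11.
- Me3SnOH cleaves the methyl ester selectively to the silylated linear dimer acid F12.
- HF·pyridine in THF frees the allylic alcohol to give the linear dimer hydroxy acid F13.
- Yamaguchi macrolactonisation at high dilution (about 1 mM) closes the ring and returns to the route at 16.

Step 12. The strongly basic iminophosphorane nitrogen may remove the proton at C3 next to the acetyl group before ring closure, eroding configuration, or the second closure may stall. Fallback: setting out from 17, both azides are hydrogenated (H2, Pd/CaCO3 poisoned with Pb(OAc)2, EtOAc with a little AcOH, rt) to (10R,13S,23R,26S)-13,26-diacetyl-10,23-diamino-1,14-dioxacyclohexacosane-2,15-dione F14. F14 is not isolated: each primary amine condenses with the acetyl group of its own half (amine–ketone cyclodehydration, six-membered), and the sequence returns to the route at 20 without any phosphorus ylide base.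

**Further compounds**

F1 | step 13 | (9R,12S)-9-azido-12-hydroxy-13-oxotetradecanoic acid | CC(=O)[C@@H](O)CC[C@H](N=[N+]=[N-])CCCCCCCC(=O)O
F2 | step 13 | 8-[(2R,5S,6S)-5-hydroxy-6-methylpiperidin-2-yl]octanoic acid | O[C@H]1CC[C@@H](CCCCCCCC(=O)O)N[C@H]1C
F3 | step 13 | 8-[(2R,5S,6S)-1-(tert-butoxycarbonyl)-5-hydroxy-6-methylpiperidin-2-yl]octanoic acid | O[C@H]1CC[C@@H](CCCCCCCC(=O)O)N(C(=O)OC(C)(C)C)[C@H]1C
F4 | step 13 | linear hetero-ester methyl ester (acid of F3 esterified by the C12 hydroxyl of 12) | O[C@H]1CC[C@@H](CCCCCCCC(=O)O[C@H](C(C)=C)CC[C@H](N=[N+]=[N-])CCCCCCCC(=O)OC)N(C(=O)OC(C)(C)C)[C@H]1C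
F5 | step 13 | seco acid of F4 | O[C@H]1CC[C@@H](CCCCCCCC(=O)O[C@H](C(C)=C)CC[C@H](N=[N+]=[N-])CCCCCCCC(=O)O)N(C(=O)OC(C)(C)C)[C@H]1C
F6 | step 13 | unsymmetrical diolide: N-Boc all-cis piperidine half, azido isopropenyl half | O1[C@H]2CC[C@@H](CCCCCCCC(=O)O[C@H](C(C)=C)CC[C@H](N=[N+]=[N-])CCCCCCCC1=O)N(C(=O)OC(C)(C)C)[C@H]2C
F7 | step 13 | unsymmetrical diolide: N-Boc all-cis piperidine half, azido acetyl half | O1[C@H]2CC[C@@H](CCCCCCCC(=O)O[C@H](C(C)=O)CC[C@H](N=[N+]=[N-])CCCCCCCC1=O)N(C(=O)OC(C)(C)C)[C@H]2C
F8 | step 13 | N-Boc derivative of 21 (ring A imine, ring B N-Boc piperidine) | CC1=N[C@@H]2CCCCCCCC(=O)O[C@H]3CC[C@@H](CCCCCCCC(=O)O[C@H]1CC2)N(C(=O)OC(C)(C)C)[C@H]3C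
F9 | step 10 | methyl (9R,12S)-9-azido-12-[(tert-butyldimethylsilyl)oxy]-13-methyltetradec-13-enoate | C=C(C)[C@@H](O[Si](C)(C)C(C)(C)C)CC[C@H](N=[N+]=[N-])CCCCCCCC(=O)OC
F10 | step 10 | (9R,12S)-9-azido-12-[(tert-butyldimethylsilyl)oxy]-13-methyltetradec-13-enoic acid | C=C(C)[C@@H](O[Si](C)(C)C(C)(C)C)CC[C@H](N=[N+]=[N-])CCCCCCCC(=O)O
F11 | step 10 | silylated linear dimer methyl ester | C=C(C)[C@@H](O[Si](C)(C)C(C)(C)C)CC[C@H](N=[N+]=[N-])CCCCCCCC(=O)O[C@H](C(C)=C)CC[C@H](N=[N+]=[N-])CCCCCCCC(=O)OC
F12 | step 10 | silylated linear dimer acid | C=C(C)[C@@H](O[Si](C)(C)C(C)(C)C)CC[C@H](N=[N+]=[N-])CCCCCCCC(=O)O[C@H](C(C)=C)CC[C@H](N=[N+]=[N-])CCCCCCCC(=O)O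
F13 | step 10 | linear dimer hydroxy acid | C=C(C)[C@@H](O)CC[C@H](N=[N+]=[N-])CCCCCCCC(=O)O[C@H](C(C)=C)CC[C@H](N=[N+]=[N-])CCCCCCCC(=O)O
F14 | step 12 | (10R,13S,23R,26S)-13,26-diacetyl-10,23-diamino-1,14-dioxacyclohexacosane-2,15-dione | O1[C@H](C(C)=O)CC[C@H](N)CCCCCCCC(=O)O[C@H](C(C)=O)CC[C@H](N)CCCCCCCC1=O
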